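## Retrosynthetic overview

1. Numbering used below (eudesmane): ring A = C1–C5 plus C10, ring B = C5–C10, C15 = oxymethyl carbon on C4, C11–C13 = propenoate on C7. Endgame disconnections: the C15–O coumarate (Mitsunobu) and C11–C12 (methoxycarbonylation of an enol triflate made from a C7 acetyl group).
2. Key disconnection: ring A is opened at C1–C10 and C2–C3. The C1–C2 unit leaves as ethylene, and a monocyclic ring-B cyclohexene remains whose C9=C10 alkene is a latent tertiary C10 radical and whose C5 substituent is a β-methoxyacrylate (C3=C4–C15).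
3. Enabling feature: in ring A a bare C1H2–C2H2 bridge lies between the methyl-bearing quaternary C10 and the vinylic C3 of a C3=C4 bond that is conjugated with C15 once C15 is an ester. Hydrogen-atom transfer to C9, radical addition to ethylene, 6-endo closure onto C3 and loss of methoxide from C3 therefore build ring A, the angular stereocentre and the enoate in one reductive [4+2] annulation.
4. Ring B and the C7 stereocentre come from (S)-carvone; the C4–C5 bond and the C5 stereocentre come from a Johnson–Claisen rearrangement of the cis allylic alcohol; C3 comes from ethyl formate.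
5. Ring order: ring B (chiral pool) first, ring A second (key step), then the two side chains.

Key step: step 6

Remark: the enol ether of 7 is drawn as the (E)-isomer expected from O-methylation in DMF; its geometry is of no consequence, because C3 becomes sp3 and then sp2 again in step 6.

## Route

Step 1
Reactants: 1 (S)-(+)-carvone, (5S)-2-methyl-5-(prop-1-en-2-yl)cyclohex-2-en-1-one
Product: 2 (5S)-5-acetyl-2-methylcyclohex-2-en-1-one
Conditions: O3, CH2Cl2/MeOH, −78 °C; then Me2S, −78 °C → rt
Reagents that add atoms: ozone ([O-][O+]=O)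
Why: Chemoselective ozonolysis, in which the electron-rich 1,1-disubstituted isopropenyl alkene should be cleaved much faster than the electron-poor enone alkene, leaving the stereocentre untouched.

Step 2
Reactants: 2 (5S)-5-acetyl-2-methylcyclohex-2-en-1-one
Product: 3 (5S)-2-methyl-5-(2-methyl-1,3-dioxolan-2-yl)cyclohex-2-en-1-one
Conditions: TMSOCH2CH2OTMS, TMSOTf (cat.), CH2Cl2, −78 °C
Reagents that add atoms: 1,2-bis(trimethylsilyloxy)ethane (C[Si](C)(C)OCCO[Si](C)(C)C)
Why: Noyori ketalization, in which the saturated methyl ketone should react far faster than the conjugated ketone, while the aprotic low-temperature conditions avoid enolization toward the only stereocentre; the dioxolane hides the side chain from the later hydride and radical steps.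

Step 3
Reactants: 3 (5S)-2-methyl-5-(2-methyl-1,3-dioxolan-2-yl)cyclohex-2-en-1-one
Product: 4 (1S,5S)-2-methyl-5-(2-methyl-1,3-dioxolan-2-yl)cyclohex-2-en-1-ol (hydroxyl cis to the dioxolanyl group)
Conditions: NaBH4, CeCl3·7H2O, MeOH, −20 °C
Reagents that add atoms: none
Why: Luche 1,2-reduction, in which axial hydride delivery to the half-chair that holds the C5 substituent equatorial should set C1 with the hydroxyl cis to that substituent, as carvone gives cis-carveol.

Step 4
Reactants: 4 (1S,5S)-2-methyl-5-(2-methyl-1,3-dioxolan-2-yl)cyclohex-2-en-1-ol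
Product: 5 ethyl 2-[(1S,5R)-2-methyl-5-(2-methyl-1,3-dioxolan-2-yl)cyclohex-2-en-1-yl]acetate (acetate chain cis to the dioxolanyl group)
Conditions: MeC(OEt)3, EtCO2H (cat.), 180 °C, sealed tube
Reagents that add atoms: triethyl orthoacetate (CC(OCC)(OCC)OCC)
Why: Johnson–Claisen rearrangement, whose suprafacial [3,3] shift should form the new C–C bond at the distal alkene carbon on the ring face that the C–O bond leaves, so the new stereocentre is set cis to the dioxolanyl group by chirality transfer, as known for cis-carveol.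

Step 5
Reactants: 5 ethyl 2-[(1S,5R)-2-methyl-5-(2-methyl-1,3-dioxolan-2-yl)cyclohex-2-en-1-yl]acetate
Product: 7 ethyl (E)-3-methoxy-2-[(1R,5R)-2-methyl-5-(2-methyl-1,3-dioxolan-2-yl)cyclohex-2-en-1-yl]prop-2-enoate, via sodium formyl-ester enolate 6 (not isolated)
Conditions: NaH, HCO2Et, THF (cat. EtOH), 0 °C → rt; then Me2SO4, DMF, rt
Reagents that add atoms: ethyl formate (O=COCC); dimethyl sulfate (COS(=O)(=O)OC)
Why: Crossed Claisen condensation with ethyl formate followed by O-methylation of the sodium enolate with the hard electrophile Me2SO4 in DMF (the β-methoxyacrylate synthesis used for strobilurins) should give the enol ether without creating a stereocentre.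

Step 6
Reactants: 7 ethyl (E)-3-methoxy-2-[(1R,5R)-2-methyl-5-(2-methyl-1,3-dioxolan-2-yl)cyclohex-2-en-1-yl]prop-2-enoate; 8 ethylene
Product: 10 ethyl (4aR,7R,8aR)-4a-methyl-7-(2-methyl-1,3-dioxolan-2-yl)-3,4,4a,5,6,7,8,8a-octahydronaphthalene-1-carboxylate, via β-methoxy ester 9 (not isolated)
Conditions: Fe(acac)3 (0.3 equiv), PhSiH3 (slow addition), ethylene (20 bar), EtOH, 60 °C; then NaOEt (0.2 equiv), 60 °C
Reagents that add atoms: none
Why: Proposed new method: an iron hydride formed from Fe(acac)3 and PhSiH3 should transfer a hydrogen atom to C9 of the only electron-rich alkene of 7, the tertiary C10 radical adds to ethylene, the primary C2 radical closes ring A by attack on C3 of the β-methoxyacrylate, and the tertiary α-ester radical at C4 is reduced by divalent iron to the enolate, which is protonated to 9 or expels methoxide directly, NaOEt then completing the E1cB loss of methanol to the C3=C4 enoate. The closest known reaction types are the Fe(acac)3/PhSiH3 reductive coupling of trisubstituted alkenes with acceptor alkenes (quaternary centres by hydrogen-atom transfer and Giese addition), hydrogen-atom-transfer-initiated radical–polar crossover annulations, radical additions to pressurized ethylene, and 6-endo radical cyclizations onto α-substituted acrylates and β-alkoxyacrylates; what is new is ethylene as the two-carbon relay between the two radical events. Ring A is the only ring closed, in the 6-endo-trig radical mode, which should be preferred over 5-exo attack because C4 is fully substituted and C3 is the electrophilic β-carbon of the acrylate. The single new stereocentre, C10, is controlled by the vicinal C5 substituent, which shares a ring face with the C7 group: ethylene should add to the opposite face, so C1 ends trans to C4, ring closure gives the trans-fused decalin with the angular methyl cis to the C7 side chain, and C5 and C7 are not touched. The step needs chemoselective hydrogen-atom transfer (secured by the ketal, which leaves the C9=C10 alkene as the only donor alkene), ethylene capture faster than reduction of the C10 radical (secured by pressure and slow silane addition), and ring closure before a second ethylene adds (secured by the built-in acrylate acceptor); the ethyl ester matches the solvent, so no ester exchange can occur.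

Step 7
Reactants: 10 ethyl (4aR,7R,8aR)-4a-methyl-7-(2-methyl-1,3-dioxolan-2-yl)-3,4,4a,5,6,7,8,8a-octahydronaphthalene-1-carboxylate
Product: 11 ethyl (4aR,7R,8aR)-7-acetyl-4a-methyl-3,4,4a,5,6,7,8,8a-octahydronaphthalene-1-carboxylate
Conditions: 1 M HCl, THF, rt
Reagents that add atoms: water (O)
Why: Acid-catalysed ketal hydrolysis, to which the conjugated ester and the ring-fusion centres are inert and under which the acetyl group stays in the thermodynamically preferred equatorial position at C7.

Step 8
Reactants: 11 ethyl (4aR,7R,8aR)-7-acetyl-4a-methyl-3,4,4a,5,6,7,8,8a-octahydronaphthalene-1-carboxylate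
Product: 12 ethyl (4aR,7R,8aR)-4a-methyl-7-[1-(trifluoromethanesulfonyloxy)ethenyl]-3,4,4a,5,6,7,8,8a-octahydronaphthalene-1-carboxylate
Conditions: KHMDS, THF, −78 °C; then PhNTf2, −78 → 0 °C
Reagents that add atoms: N-phenylbis(trifluoromethanesulfonimide) (O=S(=O)(N(c1ccccc1)S(=O)(=O)C(F)(F)F)C(F)(F)F)
Why: Kinetic deprotonation of the methyl ketone at the unhindered methyl group and O-sulfonylation of the enolate should give the terminal enol triflate, since the ester has no α-hydrogen and its γ-hydrogens sit trans to the carbonyl group and are kinetically slow to leave.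

Step 9
Reactants: 12 ethyl (4aR,7R,8aR)-4a-methyl-7-[1-(trifluoromethanesulfonyloxy)ethenyl]-3,4,4a,5,6,7,8,8a-octahydronaphthalene-1-carboxylate
Product: 13 1-[(2R,4aR,8aR)-8-(hydroxymethyl)-4a-methyl-1,2,3,4,4a,5,6,8a-octahydronaphthalen-2-yl]ethenyl trifluoromethanesulfonate
Conditions: DIBAL-H (2.5 equiv), CH2Cl2, −78 °C; Rochelle salt work-up
Reagents that add atoms: none
Why: DIBAL-H reduces the conjugated ester in the 1,2-sense to the allylic alcohol while alkenyl triflates are inert to it at −78 °C, and doing this before the second ester exists removes any need to tell two esters apart.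

Step 10
Reactants: 13 1-[(2R,4aR,8aR)-8-(hydroxymethyl)-4a-methyl-1,2,3,4,4a,5,6,8a-octahydronaphthalen-2-yl]ethenyl trifluoromethanesulfonate
Product: 14 methyl 2-[(2R,4aR,8aR)-8-(hydroxymethyl)-4a-methyl-1,2,3,4,4a,5,6,8a-octahydronaphthalen-2-yl]prop-2-enoate
Conditions: Pd(OAc)2 (5 mol %), dppp, CO (1 atm), Et3N, MeOH/DMF, 50 °C
Reagents that add atoms: carbon monoxide ([C-]#[O+]); methanol (CO)
Why: Palladium-catalysed alkoxycarbonylation of an alkenyl triflate (oxidative addition, CO insertion, methanolysis of the acyl-palladium) puts the methyl ester on the triflate carbon and so gives the α-methylene ester directly, a free allylic alcohol being neither ionized by zerovalent palladium nor competitive with solvent methanol.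

Step 11
Reactants: 14 methyl 2-[(2R,4aR,8aR)-8-(hydroxymethyl)-4a-methyl-1,2,3,4,4a,5,6,8a-octahydronaphthalen-2-yl]prop-2-enoate; 15 (E)-p-coumaric acid, (2E)-3-(4-hydroxyphenyl)prop-2-enoic acid
Product: 16 methyl 2-[(2R,4aR,8aR)-8-({[(2E)-3-(4-hydroxyphenyl)prop-2-enoyl]oxy}methyl)-4a-methyl-1,2,3,4,4a,5,6,8a-octahydronaphthalen-2-yl]prop-2-enoate (CNP0161949.1)
Conditions: PPh3, DIAD, THF, 0 °C → rt
Reagents that add atoms: none
Why: Mitsunobu esterification, in which the carboxylic acid (far more acidic than the phenol) is the pronucleophile, so the primary allylic alcohol should be esterified by SN2 displacement of its oxyphosphonium ion without phenol protection, as known for hydroxycinnamic acids, leaving the (E)-alkene and all stereocentres untouched.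

## Compound list

1 | (S)-(+)-carvone, (5S)-2-methyl-5-(prop-1-en-2-yl)cyclohex-2-en-1-one | CC(=C)[C@@H]1CC(=O)C(C)=CC1 | starting material
2 | (5S)-5-acetyl-2-methylcyclohex-2-en-1-one | CC(=O)[C@@H]1CC(=O)C(C)=CC1 | intermediate
3 | (5S)-2-methyl-5-(2-methyl-1,3-dioxolan-2-yl)cyclohex-2-en-1-one | CC1(OCCO1)[C@@H]2CC(=O)C(C)=CC2 | intermediate
4 | (1S,5S)-2-methyl-5-(2-methyl-1,3-dioxolan-2-yl)cyclohex-2-en-1-ol | CC1(OCCO1)[C@@H]2C[C@H](O)C(C)=CC2 | intermediate
5 | ethyl 2-[(1S,5R)-2-methyl-5-(2-methyl-1,3-dioxolan-2-yl)cyclohex-2-en-1-yl]acetate | CC1(OCCO1)[C@@H]2CC=C(C)[C@H](CC(=O)OCC)C2 | intermediate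
6 | sodium 3-ethoxy-2-[(1R,5R)-2-methyl-5-(2-methyl-1,3-dioxolan-2-yl)cyclohex-2-en-1-yl]-3-oxoprop-1-en-1-olate (enolate of the α-formyl ester, not isolated) | CC1(OCCO1)[C@@H]2CC=C(C)[C@H](C(=C[O-])C(=O)OCC)C2.[Na+] | intermediate
7 | ethyl (E)-3-methoxy-2-[(1R,5R)-2-methyl-5-(2-methyl-1,3-dioxolan-2-yl)cyclohex-2-en-1-yl]prop-2-enoate | CC1(OCCO1)[C@@H]2CC=C(C)[C@H](/C(=C\OC)C(=O)OCC)C2 | intermediate
8 | ethylene | C=C | starting material
9 | ethyl (4aS,7R,8aS)-2-methoxy-4a-methyl-7-(2-methyl-1,3-dioxolan-2-yl)decahydronaphthalene-1-carboxylate (epimers at C1 and C2, not isolated) | CC1(OCCO1)[C@@H]2CC[C@@]3(C)CCC(OC)C(C(=O)OCC)[C@@H]3C2 | intermediate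
10 | ethyl (4aR,7R,8aR)-4a-methyl-7-(2-methyl-1,3-dioxolan-2-yl)-3,4,4a,5,6,7,8,8a-octahydronaphthalene-1-carboxylate | CC1(OCCO1)[C@@H]2CC[C@@]3(C)CCC=C(C(=O)OCC)[C@@H]3C2 | intermediate
11 | ethyl (4aR,7R,8aR)-7-acetyl-4a-methyl-3,4,4a,5,6,7,8,8a-octahydronaphthalene-1-carboxylate | CC(=O)[C@@H]1CC[C@@]2(C)CCC=C(C(=O)OCC)[C@@H]2C1 | intermediate
12 | ethyl (4aR,7R,8aR)-4a-methyl-7-[1-(trifluoromethanesulfonyloxy)ethenyl]-3,4,4a,5,6,7,8,8a-octahydronaphthalene-1-carboxylate | C=C(OS(=O)(=O)C(F)(F)F)[C@@H]1CC[C@@]2(C)CCC=C(C(=O)OCC)[C@@H]2C1 | intermediate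
13 | 1-[(2R,4aR,8aR)-8-(hydroxymethyl)-4a-methyl-1,2,3,4,4a,5,6,8a-octahydronaphthalen-2-yl]ethenyl trifluoromethanesulfonate | C=C(OS(=O)(=O)C(F)(F)F)[C@@H]1CC[C@@]2(C)CCC=C(CO)[C@@H]2C1 | intermediate
14 | methyl 2-[(2R,4aR,8aR)-8-(hydroxymethyl)-4a-methyl-1,2,3,4,4a,5,6,8a-octahydronaphthalen-2-yl]prop-2-enoate | C=C(C(=O)OC)[C@@H]1CC[C@@]2(C)CCC=C(CO)[C@@H]2C1 | intermediate
15 | (E)-p-coumaric acid, (2E)-3-(4-hydroxyphenyl)prop-2-enoic acid | OC(=O)/C=C/c1ccc(O)cc1 | starting material
16 | methyl 2-[(2R,4aR,8aR)-8-({[(2E)-3-(4-hydroxyphenyl)prop-2-enoyl]oxy}methyl)-4a-methyl-1,2,3,4,4a,5,6,8a-octahydronaphthalen-2-yl]prop-2-enoate | C=C(C(=O)OC)[C@@H]1CC[C@@]2(C)CCC=C(COC(=O)/C=C/c3ccc(O)cc3)[C@@H]2C1 | target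

## Step count and risks

Total step count: 11. Longest linear sequence: 11 steps (from 1).

Steps most likely to fail:

Step 6 (Proposed new method). The tertiary C10 radical may be reduced to the C–H compound, or add to the acrylate of a second molecule, before it captures the unactivated ethylene; the primary radical may take up a second ethylene before it closes the ring; and the iron hydride may attack the acrylate. The fallback uses known chemistry and sets out from 7. The established Fe(acac)3/PhSiH3 reductive coupling with phenyl vinyl sulfone (EtOH/ethylene glycol, 60 °C) should form the C1–C10 bond with the same facial preference and give ethyl (E)-2-[(1R,2S,5R)-2-[2-(benzenesulfonyl)ethyl]-2-methyl-5-(2-methyl-1,3-dioxolan-2-yl)cyclohexyl]-3-methoxyprop-2-enoate F1. LDA (THF, −78 → 0 °C) should then close ring A by conjugate addition of the α-sulfonyl carbanion to C3 and loss of methoxide, giving ethyl (4aS,7R,8aR)-3-(benzenesulfonyl)-4a-methyl-7-(2-methyl-1,3-dioxolan-2-yl)-3,4,4a,5,6,7,8,8a-octahydronaphthalene-1-carboxylate F2 as a mixture of C3 epimers. Pd(PPh3)4 with NaBH4 (THF/i-PrOH, rt) should replace the allylic sulfonyl group by hydride at the allyl terminus remote from the ester, and the route is rejoined at 10.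

Step 4. The cis alcohol must turn both substituents axial (or pass through a boat) to rearrange, so under the forcing acidic conditions dehydration of the allylic alcohol to a diene and exchange of the dioxolane with ethanol may overtake the rearrangement. The fallback sets out from 4 and avoids acid and alcohol altogether. Conjugate addition of 4 to ethyl propiolate (N-methylmorpholine cat., CH2Cl2, rt) should give the allyl vinyl ether ethyl (E)-3-{[(1S,5S)-2-methyl-5-(2-methyl-1,3-dioxolan-2-yl)cyclohex-2-en-1-yl]oxy}prop-2-enoate F3. Its neutral thermal Claisen rearrangement (toluene, 180 °C, sealed tube) should deliver, with the same suprafacial chirality transfer, the α-formyl ester ethyl 2-[(1S,5R)-2-methyl-5-(2-methyl-1,3-dioxolan-2-yl)cyclohex-2-en-1-yl]-3-oxopropanoate F4 (aldehyde/enol mixture). O-Methylation (Me2SO4, K2CO3, acetone) then rejoins the route at 7, so that step 5 is bypassed as well.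

Step 11. Competing O-alkylation of the phenol, addition of the phosphine or the betaine to the α-methylene ester, and allylic transposition may erode the esterification. The fallback sets out from 14 and activates the acid instead of the alcohol. Coupling with commercial (E)-4-acetoxycinnamic acid (EDC·HCl, DMAP, CH2Cl2, rt) should give methyl 2-[(2R,4aR,8aR)-8-({[(2E)-3-(4-acetoxyphenyl)prop-2-enoyl]oxy}methyl)-4a-methyl-1,2,3,4,4a,5,6,8a-octahydronaphthalen-2-yl]prop-2-enoate F5. Brief methanolysis of the aryl acetate (K2CO3 cat., MeOH, 0 °C), which should be much faster than cleavage of the alkyl esters, then gives 16.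

Further compounds
F1 | step 6 | ethyl (E)-2-[(1R,2S,5R)-2-[2-(benzenesulfonyl)ethyl]-2-methyl-5-(2-methyl-1,3-dioxolan-2-yl)cyclohexyl]-3-methoxyprop-2-enoate | CC1(OCCO1)[C@@H]2CC[C@@](C)(CCS(=O)(=O)c3ccccc3)[C@H](/C(=C\OC)C(=O)OCC)C2
F2 | step 6 | ethyl (4aS,7R,8aR)-3-(benzenesulfonyl)-4a-methyl-7-(2-methyl-1,3-dioxolan-2-yl)-3,4,4a,5,6,7,8,8a-octahydronaphthalene-1-carboxylate (C3 epimers) | CC1(OCCO1)[C@@H]2CC[C@@]3(C)CC(S(=O)(=O)c4ccccc4)C=C(C(=O)OCC)[C@@H]3C2
F3 | step 4 | ethyl (E)-3-{[(1S,5S)-2-methyl-5-(2-methyl-1,3-dioxolan-2-yl)cyclohex-2-en-1-yl]oxy}prop-2-enoate | CC1(OCCO1)[C@@H]2C[C@H](O/C=C/C(=O)OCC)C(C)=CC2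
F4 | step 4 | ethyl 2-[(1S,5R)-2-methyl-5-(2-methyl-1,3-dioxolan-2-yl)cyclohex-2-en-1-yl]-3-oxopropanoate (aldehyde/enol mixture) | CC1(OCCO1)[C@@H]2CC=C(C)[C@H](C(C=O)C(=O)OCC)C2
F5 | step 11 | methyl 2-[(2R,4aR,8aR)-8-({[(2E)-3-(4-acetoxyphenyl)prop-2-enoyl]oxy}methyl)-4a-methyl-1,2,3,4,4a,5,6,8a-octahydronaphthalen-2-yl]prop-2-enoate | C=C(C(=O)OC)[C@@H]1CC[C@@]2(C)CCC=C(COC(=O)/C=C/c3ccc(OC(C)=O)cc3)[C@@H]2C1
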